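**Strategy.** Ring B (C5–C10) of this cis-fused eremophilane carries a trans C7-isopropenyl/C8-oxygen pair, the signature of a prenyl-to-aldehyde carbonyl-ene reaction. Everything therefore rests on disconnecting C7–C8: one Lewis-acid step closes ring B and sets C7 and C8 while creating the isopropenyl group and the C8 hydroxyl. The precursor is a ring A cyclohexane carrying the C5 prenyl group and, on C10, a C9-oxygenated C8 aldehyde. Its C9 oxygen is tied to C2 as a bridged methyl ketal, which masks the ketone, replaces a separate ether protecting group and holds C9 axial, so that only the chair leading to the 7β,8α array is open.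

Key step: step 11

Remarks on the chemistry (assumptions)
- Numbering: eremophilane numbering throughout (ring A = C1–C5 and C10, ring B = C5–C10). The target is read as 4β,5β-dimethyl, 10β-H (cis-fused), 7β-isopropenyl, 8α,9α-bis(angeloyloxy), C2 ketone, i.e. 4S,5R,7R,8R,9S,10S.
- Precursor design: in the ring B chair that gives the 7β,8α array, O9 is axial and lies under ring A, 1,3-syn to both C4 and C2. A separate axial oxygen on an sp3 C2 would collide with it, and the flipped ring A chair, with the C7, C8 and C9 substituents all equatorial, would lead to the 7α,8β isomers. O9 is therefore bonded to C2 itself, which leaves only the required chair.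
- Chemoselectivity: the prenyl alkene is present from step 1, so every later oxidation is one that spares a trisubstituted alkene.
- Assumption: the ligand antipodes in steps 1 and 7 are those that deliver the configurations drawn.

Step 1
Reactants: 1 2-methylcyclohex-2-en-1-one; 2 trimethylaluminium; 3 1-bromo-3-methylbut-2-ene
Product: 5 (2R,3S)-2,3-dimethyl-2-(3-methylbut-2-en-1-yl)cyclohexan-1-one, via aluminium enolate 4 (not isolated)
Conditions: AlMe3, Cu(O2C-2-thienyl) (2 mol%), chiral binaphthol-derived phosphoramidite (4 mol%), Et2O, −30 °C; then MeLi, THF/DMPU, 3, −30 °C → rt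
Reagents that add atoms: trimethylaluminium (2), C[Al](C)C; 1-bromo-3-methylbut-2-ene (3), CC(C)=CCBr
Why: Copper-catalysed asymmetric conjugate addition of AlMe3 to the α-substituted enone sets C4 (3S in 5) under ligand control, and the regiodefined enolate, activated as its lithium aluminate, is C-alkylated by the allylic bromide anti to the adjacent pseudo-axial methyl group (A(1,2) strain), which makes the two methyl groups cis and fixes the quaternary C5.

Step 2
Reactants: 5 (2R,3S)-2,3-dimethyl-2-(3-methylbut-2-en-1-yl)cyclohexan-1-one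
Product: 7 (5S,6R)-5,6-dimethyl-6-(3-methylbut-2-en-1-yl)cyclohex-2-en-1-one, via lithium enolate 6 (not isolated)
Conditions: LiN(i-Pr)2, THF, −78 °C; then PhS(Cl)=N-t-Bu, −78 °C
Reagents that add atoms: none
Why: Mukaiyama dehydrogenation: the ketone can enolise only towards C1 because C5 is quaternary, and the lithium enolate is sulfenylated at C1 and loses the sulfenamide by syn elimination at −78 °C, conditions under which the prenyl alkene and both stereocentres are untouched.

Step 3
Reactants: 7 (5S,6R)-5,6-dimethyl-6-(3-methylbut-2-en-1-yl)cyclohex-2-en-1-one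
Product: 8 (1S,3R,4S,6S)-3,4-dimethyl-3-(3-methylbut-2-en-1-yl)-7-oxabicyclo[4.1.0]heptan-2-one
Conditions: 30% H2O2, NaOH (cat.), MeOH, 0 °C
Reagents that add atoms: hydrogen peroxide, OO
Why: Weitz–Scheffer nucleophilic epoxidation touches only the electron-poor enone double bond and spares the electron-rich prenyl alkene; hydroperoxide is expected to add anti to the ring methyl groups (α-epoxide), but this configuration is erased in step 5.

Step 4
Reactants: 8 (1S,3R,4S,6S)-3,4-dimethyl-3-(3-methylbut-2-en-1-yl)-7-oxabicyclo[4.1.0]heptan-2-one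
Product: 9 (1S,4R,5S)-4,5-dimethyl-4-(3-methylbut-2-en-1-yl)cyclohex-2-en-1-ol
Conditions: N2H4·H2O, AcOH (cat.), MeOH, 0 °C → rt
Reagents that add atoms: none
Why: Wharton transposition: the epoxy ketone hydrazone opens the epoxide, and the resulting alkenyl diazene loses N2 to give the allylic alcohol with oxygen on C2 and the alkene at C1=C10; the carbinol centre is inherited from the epoxide and is of no consequence.

Step 5
Reactants: 9 (1S,4R,5S)-4,5-dimethyl-4-(3-methylbut-2-en-1-yl)cyclohex-2-en-1-ol
Product: 10 (4R,5S)-4,5-dimethyl-4-(3-methylbut-2-en-1-yl)cyclohex-2-en-1-one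
Conditions: DMP, CH2Cl2, 0 °C → rt
Reagents that add atoms: none
Why: Dess–Martin oxidation of the secondary allylic alcohol gives the 1,3-transposed enone under neutral conditions, without touching the prenyl group or the C4/C5 centres.

Step 6
Reactants: 10 (4R,5S)-4,5-dimethyl-4-(3-methylbut-2-en-1-yl)cyclohex-2-en-1-one; 11 vinylmagnesium bromide
Product: 13 (3R,4R,5S)-3-ethenyl-4,5-dimethyl-4-(3-methylbut-2-en-1-yl)cyclohexan-1-one, via silyl enol ether 12 (not isolated)
Conditions: CH2=CHMgBr, CuBr·SMe2 (10 mol%), Me3SiCl, THF, −78 °C; then 1 M HCl, 0 °C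
Reagents that add atoms: vinylmagnesium bromide (11), C=C[Mg]Br
Why: Copper-catalysed, silyl-chloride-accelerated conjugate addition of the vinyl Grignard reagent; the vinyl group enters C10 axially, anti to the axial C5 methyl and trans to the C4 methyl (the usual trans-3,4/trans-3,5 preference of cyclohexenones), hence cis to the prenyl group as the cis ring fusion requires, and the enol ether is hydrolysed on work-up.

Step 7
Reactants: 13 (3R,4R,5S)-3-ethenyl-4,5-dimethyl-4-(3-methylbut-2-en-1-yl)cyclohexan-1-one
Product: 15 (3S,4R,5S)-3-[(1S)-1,2-dihydroxyethyl]-4,5-dimethyl-4-(3-methylbut-2-en-1-yl)cyclohexan-1-one, via bis(boronate) 14 (not isolated)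
Conditions: B2pin2, Pt(dba)3 (3 mol%), chiral TADDOL-derived phenylphosphonite (6 mol%), THF, 60 °C; then 30% H2O2, NaOH, THF/H2O, 0 °C
Reagents that add atoms: hydrogen peroxide, OO
Why: Platinum-catalysed enantioselective 1,2-diboration attacks only the monosubstituted vinyl group (the trisubstituted prenyl alkene and the ketone do not react), the ligand antipode sets C9 (S) by catalyst control, and both C–B bonds are oxidised with retention.

Step 8
Reactants: 15 (3S,4R,5S)-3-[(1S)-1,2-dihydroxyethyl]-4,5-dimethyl-4-(3-methylbut-2-en-1-yl)cyclohexan-1-one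
Product: 16 (2S)-2-[(1S,2R,3S)-2,3-dimethyl-2-(3-methylbut-2-en-1-yl)-5-oxocyclohexyl]-2-hydroxyacetic acid
Conditions: TEMPO (10 mol%), NaClO2, NaOCl (5 mol%), NaH2PO4/Na2HPO4 buffer (pH 6.8), MeCN, 35 °C
Reagents that add atoms: sodium chlorite, [Na+].[O-]Cl=O
Why: Nitroxyl-catalysed chlorite oxidation (TEMPO/NaClO2 with catalytic hypochlorite) converts the primary hydroxyl of a terminal 1,2-diol into the carboxylic acid via the aldehyde hydrate, while the hindered secondary C9 hydroxyl, the ketone and, at the low steady-state hypochlorite level, the prenyl alkene are left alone; C9 is not epimerised at near-neutral pH.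

Step 9
Reactants: 16 (2S)-2-[(1S,2R,3S)-2,3-dimethyl-2-(3-methylbut-2-en-1-yl)-5-oxocyclohexyl]-2-hydroxyacetic acid
Product: 18 methyl (1S,2R,3S,5S,7S)-5-methoxy-2,3-dimethyl-2-(3-methylbut-2-en-1-yl)-6-oxabicyclo[3.2.1]octane-7-carboxylate, via dimethyl ketal ester 17 (not isolated)
Conditions: MeOH, HC(OMe)3, CSA (cat.), rt; then evaporation, PPTS (cat.), benzene, 4 Å MS, 60 °C (removal of MeOH)
Reagents that add atoms: methanol, CO
Why: Fischer esterification and ketalisation first give the open dimethyl ketal 17; once methanol is removed, acid-catalysed transketalisation through the C2 oxocarbenium ion closes the five-membered O9–C2 bridge (intramolecular addition of an alcohol to an oxocarbenium/enol ether remains downhill against the strain of the bridge), and the configuration at C2 is dictated by the α-axial C10–C9 bond.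

Step 10
Reactants: 18 methyl (1S,2R,3S,5S,7S)-5-methoxy-2,3-dimethyl-2-(3-methylbut-2-en-1-yl)-6-oxabicyclo[3.2.1]octane-7-carboxylate
Product: 19 (1S,2R,3S,5S,7S)-5-methoxy-2,3-dimethyl-2-(3-methylbut-2-en-1-yl)-6-oxabicyclo[3.2.1]octane-7-carbaldehyde
Conditions: i-Bu2AlH (1.2 equiv), CH2Cl2, −78 °C; aq. KNaC4H4O6 (potassium sodium tartrate) work-up
Reagents that add atoms: none
Why: Partial reduction of an α-alkoxy methyl ester with i-Bu2AlH at −78 °C stops at the chelated aluminium hemiacetal, which releases the aldehyde on work-up without epimerising C9; the bridgehead ketal is inert to the hydride at this temperature, and 19 is used crude.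

Step 11
Reactants: 19 (1S,2R,3S,5S,7S)-5-methoxy-2,3-dimethyl-2-(3-methylbut-2-en-1-yl)-6-oxabicyclo[3.2.1]octane-7-carbaldehyde
Product: 20 2α,9α-epoxy-2β-methoxy-10βH-eremophil-11-en-8α-ol (2S,4S,5R,7R,8R,9S,10S)
Conditions: Me2AlCl (2.5 equiv), CH2Cl2, −78 °C; aq. NaHCO3
Reagents that add atoms: none
Why: Two equivalents of Me2AlCl give a cationic Me2Al chelate between the aldehyde oxygen O8 and the bridging ketal oxygen O9, and C7 of the trisubstituted alkene then bonds to the activated C8 while an allylic methyl hydrogen shifts to O8 in a concerted, asynchronous six-centre ene array. The closest known reaction is the type 1 Lewis-acid carbonyl-ene cyclisation of citronellal to isopulegol, here with a chelating α-alkoxy aldehyde. Ring B is closed in a 6-exo-trig sense (C7 onto the exocyclic C8=O8 bond) through a chair. C8 is controlled by the chelate, which needs O8 gauche to the axial O9 and therefore equatorial (8α-OH), and C7 by the chair itself, the isopropylidene unit taking the equatorial site because the axial one is blocked by O9 and C4 (7β-isopropenyl, trans to the hydroxyl). The selectivity the step needs is closure through the ring A chair with C10–C9 axial and not through the flipped chair, which would put every ring B substituent equatorial and give the 7α,8β isomer; the O9–C2 ketal bridge secures this because it fixes C9 axial and holds the aldehyde over C6–C7, so the flipped chair cannot be reached. Low temperature and the proton-scavenging Lewis acid (methane is lost from the aluminium alkoxide) keep the bridgehead ketal and the new isopropenyl group intact.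

Step 12
Reactants: 20 2α,9α-epoxy-2β-methoxy-10βH-eremophil-11-en-8α-ol
Product: 21 8α,9α-dihydroxy-10βH-eremophil-11-en-2-one
Conditions: PPTS, acetone/H2O (10:1), 40 °C
Reagents that add atoms: water, O
Why: Acid-catalysed hydrolysis of the mixed ketal (opening at O9, capture of the C2 oxocarbenium ion by water, loss of methanol) frees the C2 ketone and the C9 hydroxyl under conditions mild enough for the isopropenyl group; no stereocentre is involved and 21 may sit partly as its internal C2–O9 hemiketal.

Step 13
Reactants: 21 8α,9α-dihydroxy-10βH-eremophil-11-en-2-one; 22 angelic acid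
Product: 23 8α,9α-bis(angeloyloxy)-10βH-eremophil-11-en-2-one (CNP0249036.1)
Conditions: 22, 2,4,6-trichlorobenzoyl chloride, Et3N, toluene, rt; then 21, 80 °C
Reagents that add atoms: angelic acid (22), C/C=C(/C)C(=O)O
Why: Yamaguchi-type esterification with the preformed angelic 2,4,6-trichlorobenzoic mixed anhydride, run hot without a nucleophilic catalyst, acylates both hydroxyls with retention of the Z geometry (no conjugate-addition pathway to tiglate), the open hydroxy ketone being drained from its hemiketal as the C9 hydroxyl is acylated.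

Compound list
1 | 2-methylcyclohex-2-en-1-one | CC1=CCCCC1=O | starting material
2 | trimethylaluminium | C[Al](C)C | starting material
3 | 1-bromo-3-methylbut-2-ene (prenyl bromide) | CC(C)=CCBr | starting material
4 | dimethylaluminium (3S)-2,3-dimethylcyclohex-1-en-1-olate | C[Al](C)OC1=C(C)[C@@H](C)CCC1 | intermediate
5 | (2R,3S)-2,3-dimethyl-2-(3-methylbut-2-en-1-yl)cyclohexan-1-one | CC(C)=CC[C@@]1(C)C(=O)CCC[C@@H]1C | intermediate
6 | lithium (5S,6R)-5,6-dimethyl-6-(3-methylbut-2-en-1-yl)cyclohex-1-en-1-olate | CC(C)=CC[C@@]1(C)C(O[Li])=CCC[C@@H]1C | intermediate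
7 | (5S,6R)-5,6-dimethyl-6-(3-methylbut-2-en-1-yl)cyclohex-2-en-1-one | CC(C)=CC[C@@]1(C)C(=O)C=CC[C@@H]1C | intermediate
8 | (1S,3R,4S,6S)-3,4-dimethyl-3-(3-methylbut-2-en-1-yl)-7-oxabicyclo[4.1.0]heptan-2-one (epoxide anti to the ring methyl groups) | CC(C)=CC[C@@]1(C)C(=O)[C@H]2O[C@H]2C[C@@H]1C | intermediate
9 | (1S,4R,5S)-4,5-dimethyl-4-(3-methylbut-2-en-1-yl)cyclohex-2-en-1-ol | CC(C)=CC[C@@]1(C)C=C[C@@H](O)C[C@@H]1C | intermediate
10 | (4R,5S)-4,5-dimethyl-4-(3-methylbut-2-en-1-yl)cyclohex-2-en-1-one | CC(C)=CC[C@@]1(C)C=CC(=O)C[C@@H]1C | intermediate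
11 | vinylmagnesium bromide | C=C[Mg]Br | starting material
12 | trimethylsilyl enol ether of 13 (C1=C2 enol ether, configuration as in 13) | CC(C)=CC[C@@]1(C)[C@H](C=C(O[Si](C)(C)C)C[C@@H]1C)C=C | intermediate
13 | (3R,4R,5S)-3-ethenyl-4,5-dimethyl-4-(3-methylbut-2-en-1-yl)cyclohexan-1-one | CC(C)=CC[C@@]1(C)[C@H](CC(=O)C[C@@H]1C)C=C | intermediate
14 | C8,C9-bis(pinacolatoboryl) adduct of 13 (boron on C9 with the configuration of the later hydroxyl) | CC(C)=CC[C@@]1(C)[C@H](CC(=O)C[C@@H]1C)[C@H](B2OC(C)(C)C(C)(C)O2)CB3OC(C)(C)C(C)(C)O3 | intermediate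
15 | (3S,4R,5S)-3-[(1S)-1,2-dihydroxyethyl]-4,5-dimethyl-4-(3-methylbut-2-en-1-yl)cyclohexan-1-one | CC(C)=CC[C@@]1(C)[C@H](CC(=O)C[C@@H]1C)[C@H](O)CO | intermediate
16 | (2S)-2-[(1S,2R,3S)-2,3-dimethyl-2-(3-methylbut-2-en-1-yl)-5-oxocyclohexyl]-2-hydroxyacetic acid | CC(C)=CC[C@@]1(C)[C@H](CC(=O)C[C@@H]1C)[C@H](O)C(=O)O | intermediate
17 | methyl (2S)-2-[(1S,2R,3S)-5,5-dimethoxy-2,3-dimethyl-2-(3-methylbut-2-en-1-yl)cyclohexyl]-2-hydroxyacetate | CC(C)=CC[C@@]1(C)[C@H](CC(OC)(OC)C[C@@H]1C)[C@H](O)C(=O)OC | intermediate
18 | methyl (1S,2R,3S,5S,7S)-5-methoxy-2,3-dimethyl-2-(3-methylbut-2-en-1-yl)-6-oxabicyclo[3.2.1]octane-7-carboxylate (O9 bonded to C2, methoxy on C2 β, ester on the side of the three-carbon bridge) | CC(C)=CC[C@@]1(C)[C@@H]2C[C@](OC)(C[C@@H]1C)O[C@@H]2C(=O)OC | intermediate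
19 | (1S,2R,3S,5S,7S)-5-methoxy-2,3-dimethyl-2-(3-methylbut-2-en-1-yl)-6-oxabicyclo[3.2.1]octane-7-carbaldehyde (key-step precursor) | CC(C)=CC[C@@]1(C)[C@@H]2C[C@](OC)(C[C@@H]1C)O[C@@H]2C=O | intermediate
20 | 2α,9α-epoxy-2β-methoxy-10βH-eremophil-11-en-8α-ol (key-step product; 7β-isopropenyl, 4β,5β-dimethyl) | C=C(C)[C@H]1C[C@@]2(C)[C@@H]3C[C@](OC)(C[C@@H]2C)O[C@@H]3[C@@H]1O | intermediate
21 | 8α,9α-dihydroxy-10βH-eremophil-11-en-2-one, (4S,4aR,6R,7R,8S,8aS)-7,8-dihydroxy-4,4a-dimethyl-6-(prop-1-en-2-yl)octahydronaphthalen-2(1H)-one | C=C(C)[C@H]1C[C@@]2(C)[C@H](CC(=O)C[C@@H]2C)[C@H](O)[C@@H]1O | intermediate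
22 | angelic acid, (2Z)-2-methylbut-2-enoic acid | C/C=C(/C)C(=O)O | starting material
23 | CNP0249036.1, 8α,9α-bis(angeloyloxy)-10βH-eremophil-11-en-2-one | C=C(C)[C@H]1C[C@@]2(C)[C@H](CC(=O)C[C@@H]2C)[C@H](OC(=O)/C(C)=C\C)[C@@H]1OC(=O)/C(C)=C\C | target

Total step count: 13
Longest linear sequence: 13 steps (1 → 23)

Steps most likely to fail

Step 11 (key step). What may go wrong: ionisation of the strained O9–C2 ketal bridge by the Lewis acid, which would release the conformational lock and open the way to methyl transfer from aluminium or Prins-type capture of the oxocarbenium ion; alternatively, closure with an axial carbonyl oxygen would give the C8 epimer. Fallback: it sets out from ester 18 and comes back at 20, replacing the ene reaction by an intramolecular Nozaki–Hiyama allylation. Ene-type allylic chlorination of the prenyl group with hypochlorous acid (Ca(OCl)2, solid CO2, CH2Cl2/H2O, 0 °C) should give the transposed secondary allylic chloride, the 2-(2-chloro-3-methylbut-3-en-1-yl) ester F1. Reduction with i-Bu2AlH at −78 °C gives the chloro aldehyde F2. CrCl2 (divalent chromium) in THF then forms the allylchromium species, which adds to the aldehyde through its γ-carbon C7 in a chair transition state. These conditions are neutral and leave the ketal alone; the allylic transposition restores the isopropenyl group and should give the 7,8-trans alcohol 20.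

Step 8. What may go wrong: oxidative glycol cleavage between C8 and C9, over-oxidation of the C9 carbinol, or chlorination of the prenyl alkene by hypochlorite. Fallback: it sets out from diol 15 and comes back at aldehyde 19, differentiating the two hydroxyls by protection instead of by a selective oxidation. Pivaloyl chloride and pyridine at 0 °C acylate only the primary C8 hydroxyl to give the primary pivalate F3. The ketalisation conditions of step 9 close the same O9–C2 bridge to give the bridged ketal pivalate F4. i-Bu2AlH removes the pivaloyl group to give the bridged ketal primary alcohol F5, and DMP with pyridine oxidises F5 to 19. This avoids both the chlorite oxidation and the ester half-reduction.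

Step 13. What may go wrong: Z-to-E isomerisation of the angeloyl groups to tiglates, and slow acylation of the axial C9 hydroxyl, which is hindered and partly tied up as the hemiketal. Fallback: it sets out from diol 21 and comes back at 23, building the Z-alkenes after the ester bonds are in place. Both hydroxyls are esterified with 2-[bis(2,2,2-trifluoroethoxy)phosphoryl]propanoic acid (DCC, DMAP, CH2Cl2; no isomerisable alkene is present in the acyl group) to give the bis(phosphonopropanoate) F6. A double Still–Gennari olefination with acetaldehyde (KN(SiMe3)2, 18-crown-6, THF, −78 °C) then installs both (Z)-2-methylbut-2-enoates, the phosphonate α-protons being more acidic than those next to the C2 ketone.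

Further compounds
F1 | step 11 | methyl (1S,2R,3S,5S,7S)-2-(2-chloro-3-methylbut-3-en-1-yl)-5-methoxy-2,3-dimethyl-6-oxabicyclo[3.2.1]octane-7-carboxylate (both C–Cl epimers) | C=C(C)C(Cl)C[C@@]1(C)[C@@H]2C[C@](OC)(C[C@@H]1C)O[C@@H]2C(=O)OC
F2 | step 11 | (1S,2R,3S,5S,7S)-2-(2-chloro-3-methylbut-3-en-1-yl)-5-methoxy-2,3-dimethyl-6-oxabicyclo[3.2.1]octane-7-carbaldehyde (both C–Cl epimers) | C=C(C)C(Cl)C[C@@]1(C)[C@@H]2C[C@](OC)(C[C@@H]1C)O[C@@H]2C=O
F3 | step 8 | (2S)-2-[(1S,2R,3S)-2,3-dimethyl-2-(3-methylbut-2-en-1-yl)-5-oxocyclohexyl]-2-hydroxyethyl 2,2-dimethylpropanoate | CC(C)=CC[C@@]1(C)[C@H](CC(=O)C[C@@H]1C)[C@H](O)COC(=O)C(C)(C)C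
F4 | step 8 | [(1S,2R,3S,5S,7S)-5-methoxy-2,3-dimethyl-2-(3-methylbut-2-en-1-yl)-6-oxabicyclo[3.2.1]octan-7-yl]methyl 2,2-dimethylpropanoate | CC(C)=CC[C@@]1(C)[C@@H]2C[C@](OC)(C[C@@H]1C)O[C@@H]2COC(=O)C(C)(C)C
F5 | step 8 | [(1S,2R,3S,5S,7S)-5-methoxy-2,3-dimethyl-2-(3-methylbut-2-en-1-yl)-6-oxabicyclo[3.2.1]octan-7-yl]methanol | CC(C)=CC[C@@]1(C)[C@@H]2C[C@](OC)(C[C@@H]1C)O[C@@H]2CO
F6 | step 13 | 8α,9α-bis{2-[bis(2,2,2-trifluoroethoxy)phosphoryl]propanoyloxy}-10βH-eremophil-11-en-2-one (phosphonate α-centres as mixtures) | C=C(C)[C@H]1C[C@@]2(C)[C@H](CC(=O)C[C@@H]2C)[C@H](OC(=O)C(C)P(=O)(OCC(F)(F)F)OCC(F)(F)F)[C@@H]1OC(=O)C(C)P(=O)(OCC(F)(F)F)OCC(F)(F)F
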